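**Retrosynthetic overview**
- Ester C–O bond: the target comes from the cis-3α,4α-diol and (S)-3-methylpentanoic acid; only the secondary axial hydroxyl is acylated.
- Ring C3–O and C4–O bonds: both are made in one α-face syn-dihydroxylation of the Δ3 olefin of eudesma-3,7(11)-dien-8-one. This is the stereo-defining key step and sets C3 and C4.
- C5–C10 bond: the dienone comes from achiral germacrone by an enantioselective, proton-triggered transannular cyclisation, which sets C5 and C10.
- Ring order: rings A and B form together in that single event from the ten-membered ring. The isopropylidene ketone of ring B is carried unchanged from germacrone.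

Assumption: germacrone (crystalline isolate of zdravets or Curcuma oil) and single-enantiomer (S)-3-methylpentanoic acid are bought; the catalyst enantiomer that gives the (4aR,8aR) product in step 1 is identified in one screening run, since its sense of induction cannot be predicted.

**Step 1**
Reactants: 1 germacrone [(3E,7E)-3,7-dimethyl-10-(propan-2-ylidene)cyclodeca-3,7-dien-1-one]
Product: 3 (4aR,8aR)-5,8a-dimethyl-3-(propan-2-ylidene)-3,4,4a,7,8,8a-hexahydronaphthalen-2(1H)-one [eudesma-3,7(11)-dien-8-one; 5α-H; 10β-CH3; trans-fused], via 8-oxoeudesm-7(11)-en-4-yl cation 2 (not isolated)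
Conditions: confined chiral IDPi Brønsted acid (BINOL-derived imidodiphosphorimidate, N-triflyl core, 3 mol %), CHCl3/cyclohexane (1:1), −40 °C, 24–48 h; Et3N quench; AgNO3-impregnated silica
Reagents that add atoms: none
Why: Proposed new method: enantioselective proton-triggered transannular cyclisation of an achiral ten-membered 1(10),4-diene by a confined chiral Brønsted acid. The acid, held by a hydrogen bond to the C8 carbonyl, protonates C1 of the C1=C10 olefin in one of the two rapidly interconverting mirror-image crossed conformers of 1; C5 of the C4=C5 olefin closes onto C10 through a chair–chair arrangement, so 5-H ends anti to 10-CH3 (trans-decalin) and both centres are set together, their absolute sense dictated by the chiral anion; the anion, resting over the C1–C3 edge, removes the axial 3-H of cation 2 to give the Δ3 olefin and returns the proton. Closest known reaction types: the racemic acid-induced transannular cyclisation of germacrone to selinadienones, and IDPi-catalysed asymmetric cation–olefin (polyene) cyclisations.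

**Step 2**
Reactants: 3 (4aR,8aR)-eudesma-3,7(11)-dien-8-one
Product: 5 (4aR,5S,6R,8aR)-5,6-dihydroxy-5,8a-dimethyl-3-(propan-2-ylidene)octahydronaphthalen-2(1H)-one [3α,4α-dihydroxyeudesm-7(11)-en-8-one; 4β-CH3], via cyclic osmate ester 4 (not isolated)
Conditions: OsO4 (2 mol %), NMO (1.2 equiv), acetone/H2O (5:1), 0 °C to rt; aq Na2SO3; recrystallise (EtOAc/hexane) to upgrade ee
Reagents that add atoms: osmium tetroxide O=[Os](=O)(=O)=O (delivers both oxygen atoms); N-methylmorpholine N-oxide C[N+]1([O-])CCOCC1 (replenishes the oxygen on osmium); water O (hydrolyses 4, gives the hydroxyl hydrogens)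
Why: Upjohn syn-dihydroxylation: OsO4 adds suprafacially ([3+2]) to the electron-rich trisubstituted Δ3 olefin from the α face, anti to the axial 10β-methyl that is 1,3-diaxial to C4, so both C–O bonds form cis on the α face (3α-OH axial, 4α-OH equatorial, 4-CH3 β) through the hexavalent osmium glycolate 4, while the electron-poor tetrasubstituted enone olefin is left alone.

**Step 3**
Reactants: 5 3α,4α-dihydroxyeudesm-7(11)-en-8-one; 6 (S)-3-methylpentanoic acid
Product: 8 (1S,2R,4aR,8aR)-1-hydroxy-1,4a-dimethyl-6-oxo-7-(propan-2-ylidene)decahydronaphthalen-2-yl (3S)-3-methylpentanoate, via O-acylisourea 7 (not isolated)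
Conditions: 6 (1.5 equiv), DCC (1.6 equiv), DMAP (0.5 equiv), CH2Cl2, 0 °C to rt
Reagents that add atoms: none
Why: Steglich esterification: DMAP-catalysed acyl transfer from 7 acylates only the secondary 3α-hydroxyl (the tertiary 4α-hydroxyl is inert here); no stereocentre is formed or touched, and the acid's stereocentre is β to the carbonyl and cannot epimerise.

**Compound list**
1 | germacrone, (3E,7E)-3,7-dimethyl-10-(propan-2-ylidene)cyclodeca-3,7-dien-1-one | C/C1=C\CC/C(C)=C/CC(=C(C)C)C(=O)C1 | starting material
2 | 8-oxoeudesm-7(11)-en-4-yl cation (5α-H, 10β-CH3; ion pair with the catalyst anion) | C[C+]1CCC[C@]2(C)CC(=O)C(=C(C)C)C[C@H]21 | intermediate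
3 | (4aR,8aR)-5,8a-dimethyl-3-(propan-2-ylidene)-3,4,4a,7,8,8a-hexahydronaphthalen-2(1H)-one, eudesma-3,7(11)-dien-8-one | CC1=CCC[C@]2(C)CC(=O)C(=C(C)C)C[C@H]21 | intermediate
4 | cyclic osmate ester (hexavalent osmium 3α,4α-glycolate of 5) | O=[Os]3(=O)O[C@@H]1CC[C@]2(C)CC(=O)C(=C(C)C)C[C@H]2[C@]1(C)O3 | intermediate
5 | (4aR,5S,6R,8aR)-5,6-dihydroxy-5,8a-dimethyl-3-(propan-2-ylidene)octahydronaphthalen-2(1H)-one, 3α,4α-dihydroxyeudesm-7(11)-en-8-one | O[C@@H]1CC[C@]2(C)CC(=O)C(=C(C)C)C[C@H]2[C@]1(C)O | intermediate
6 | (S)-3-methylpentanoic acid | CC[C@H](C)CC(=O)O | starting material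
7 | N,N'-dicyclohexyl-O-[(3S)-3-methylpentanoyl]isourea | CC[C@H](C)CC(=O)OC(=NC1CCCCC1)NC1CCCCC1 | intermediate
8 | (1S,2R,4aR,8aR)-1-hydroxy-1,4a-dimethyl-6-oxo-7-(propan-2-ylidene)decahydronaphthalen-2-yl (3S)-3-methylpentanoate | CC[C@H](C)CC(=O)O[C@@H]1CC[C@]2(C)CC(=O)C(=C(C)C)C[C@H]2[C@]1(C)O | target

**Totals**
Total step count: 3. Longest linear sequence: 3 steps (1 to 3 to 5 to 8).

**Steps most likely to fail, with fallbacks**

Step 1 (the proposed new step). The risks are insufficient ee and loss of the proton toward the exocyclic or tetrasubstituted olefin instead of Δ3. The fallback uses known chemistry, sets out from 1 and comes back at 3. Germacrone 1 is cyclised with an achiral acid (TsOH·H2O, CH2Cl2, 0 °C), the established acid-induced transannular cyclisation. This gives 3 as the racemate, that is, together with its mirror image (4aS,8aS)-eudesma-3,7(11)-dien-8-one F1. The Δ3 compound is freed from double-bond isomers on AgNO3-impregnated silica, and the racemate is resolved by preparative chiral-phase SFC (amylose carbamate column). The (4aR,8aR) enantiomer 3 continues with step 2.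

Step 3. The risk is slow acylation of the axial 3α-hydroxyl next to the quaternary carbinol. The fallback sets out from 5 and comes back at 8, and replaces acyl substitution by addition of the alcohol to a ketene made by Arndt–Eistert homologation. Purchased (S)-2-methylbutanoic acid F6 is converted with oxalyl chloride and catalytic DMF into (S)-2-methylbutanoyl chloride F7. Diazomethane in Et2O at 0 °C gives (S)-1-diazo-3-methylpentan-2-one F8. Silver benzoate (AgO2CPh, catalytic) and Et3N in THF, in the presence of 5, trigger the Wolff rearrangement; the sec-butyl group migrates with retention to give the ketene (S)-3-methylpent-1-en-1-one F9. The small, very electrophilic ketene adds the 3α-hydroxyl of 5 to give 8.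

Step 2. The risks are over-oxidation or attack at the enone olefin. The fallback sets out from 3 and comes back at 8, so it also replaces step 3. It builds the cis arrangement by neighbouring-group participation instead of osmylation.
- mCPBA (NaHCO3, CH2Cl2, 0 °C) epoxidises 3 from the α face to 3α,4α-epoxyeudesm-7(11)-en-8-one F2.
- Aqueous HBr (48 %, CH2Cl2, −10 °C) opens F2 trans-diaxially at the tertiary carbon to 4β-bromo-3α-hydroxyeudesm-7(11)-en-8-one F3 (4-CH3 now α).
- F3 is esterified with 6 (DCC, DMAP) to 4β-bromo-8-oxoeudesm-7(11)-en-3α-yl (3S)-3-methylpentanoate F4.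
- AgBF4 in wet acetone (0 °C) ionises the tertiary bromide with anchimeric assistance of the anti-periplanar 3α-ester. This gives the α-face cis-fused 2-[(2S)-2-methylbutyl]-1,3-dioxolan-2-ylium ion F5, with inversion at C4 (4-CH3 returns to β).
- Water opens F5 to the axial ester and equatorial alcohol, which is 8 (the second half of a Woodward cis-hydroxylation).

**Further compounds**
F1 | step 1 | (4aS,8aS)-5,8a-dimethyl-3-(propan-2-ylidene)-3,4,4a,7,8,8a-hexahydronaphthalen-2(1H)-one (mirror image of 3) | CC1=CCC[C@@]2(C)CC(=O)C(=C(C)C)C[C@@H]21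
F2 | step 2 | 3α,4α-epoxyeudesm-7(11)-en-8-one | O3[C@@H]1CC[C@]2(C)CC(=O)C(=C(C)C)C[C@H]2[C@@]13C
F3 | step 2 | 4β-bromo-3α-hydroxyeudesm-7(11)-en-8-one (4-CH3 α) | O[C@@H]1CC[C@]2(C)CC(=O)C(=C(C)C)C[C@H]2[C@@]1(C)Br
F4 | step 2 | 4β-bromo-8-oxoeudesm-7(11)-en-3α-yl (3S)-3-methylpentanoate | CC[C@H](C)CC(=O)O[C@@H]1CC[C@]2(C)CC(=O)C(=C(C)C)C[C@H]2[C@@]1(C)Br
F5 | step 2 | 3α,4α-cis-fused 2-[(2S)-2-methylbutyl]-1,3-dioxolan-2-ylium ion | O3[C@@H]1CC[C@]2(C)CC(=O)C(=C(C)C)C[C@H]2[C@]1(C)[O+]=C3C[C@@H](C)CC
F6 | step 3 | (S)-2-methylbutanoic acid (purchased starting material of the fallback) | CC[C@H](C)C(=O)O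
F7 | step 3 | (S)-2-methylbutanoyl chloride | CC[C@H](C)C(Cl)=O
F8 | step 3 | (S)-1-diazo-3-methylpentan-2-one | CC[C@H](C)C(=O)C=[N+]=[N-]
F9 | step 3 | (S)-3-methylpent-1-en-1-one (ketene) | CC[C@H](C)C=C=O
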